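The plan rests on cutting the C11–C12 bond (counted from the ester oxygen) of the straight, saturated O–(CH2)25–CH3 chain. Both carbons are plain methylenes, well removed from the ester oxygen and from the benzene ring, so each can be generated as an unstabilised primary radical. A crossed Kolbe electrolysis does this in one operation. Two carboxylic acids lose CO2 at a platinum anode, and the C11 and C15 radicals join to give the complete C26 ester. The precursor is 12-hydroxydodecanoic acid already O-acylated by the 3-arylpropanoic acid, with its phenol masked as the acetate. Palmitic acid is the partner. Aminolysis of the aryl acetate then ends the route.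

Key step: step 5

Remark: the alkyl chain of the target is read as 26 carbons, 11 left from the C12 hydroxy acid and 15 left from palmitic acid after each loses CO2. The molecule has no stereocentre and no C=C bond, so no stereochemical control is needed.

Step 1
Reactants: 1 phloretic acid (3-(4-hydroxyphenyl)propanoic acid)
Product: 2 O-acetylphloretic acid (3-(4-acetoxyphenyl)propanoic acid)
Conditions: Ac2O (1.3 equiv), 2 M aq NaOH (2.2 equiv), 0 °C, 30 min; then 2 M HCl to pH 2, filter
Reagents that add atoms: acetic anhydride, CC(=O)OC(C)=O
Why: Schotten–Baumann-type O-acetylation: in cold aqueous alkali the phenoxide is the only lasting acyl acceptor, since water at once reverses any acyl transfer to the carboxylate, and prompt acidification should precipitate 2 before the new aryl ester can hydrolyse.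

Step 2
Reactants: 3 sabinic acid (12-hydroxydodecanoic acid)
Product: 4 benzyl 12-hydroxydodecanoate
Conditions: BnBr (1.05 equiv), KHCO3 (1.5 equiv), DMF, rt to 40 °C
Reagents that add atoms: benzyl bromide, BrCc1ccccc1
Why: SN2 O-alkylation of a carboxylate: hydrogencarbonate ionises only the CO2H group, so the carboxylate should take up benzyl bromide while the primary alcohol stays neutral and unalkylated, and the low temperature avoids self-esterification of the hydroxy acid.

Step 3
Reactants: 2 O-acetylphloretic acid (1.1 equiv); 4 benzyl 12-hydroxydodecanoate
Product: 5 benzyl 12-{[3-(4-acetoxyphenyl)propanoyl]oxy}dodecanoate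
Conditions: EDC·HCl (1.3 equiv), DMAP (0.1 equiv), CH2Cl2, 0 °C to rt
Reagents that add atoms: none
Why: Steglich esterification: the carbodiimide activates the only free CO2H present and DMAP relays the acyl group to the only free OH present, and a slight excess of 2, little DMAP and a cold start should make this far faster than any acetyl migration from the aryl acetate.

Step 4
Reactants: 5 benzyl 12-{[3-(4-acetoxyphenyl)propanoyl]oxy}dodecanoate
Product: 6 Kolbe acid 12-{[3-(4-acetoxyphenyl)propanoyl]oxy}dodecanoic acid
Conditions: H2 (1 atm), 10% Pd/C, EtOAc, rt
Reagents that add atoms: none
Why: Catalytic hydrogenolysis of a benzyl ester: only the benzylic C–O bond is cleaved on palladium under one atmosphere of hydrogen, while the aryl acetate, the alkyl ester and the benzene ring are inert in a neutral aprotic solvent.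

Step 5
Reactants: 6 Kolbe acid 12-{[3-(4-acetoxyphenyl)propanoyl]oxy}dodecanoic acid; 7 palmitic acid (hexadecanoic acid)
Product: 10 hexacosyl 3-(4-acetoxyphenyl)propanoate, via acyloxyundecyl radical 8 (not isolated), via pentadecyl radical 9 (not isolated)
Conditions: 7 (5 equiv), Et3N (0.08 equiv per CO2H), MeCN/heptane (two liquid phases, vigorous stirring), smooth Pt anode and Pt cathode 1–2 mm apart, undivided cell, 0.25 A cm−2, polarity swapped every few minutes, 50 °C, about 1.3 F per mol CO2H, current cut while the mixture is still acidic; silica gel, hexane then hexane/EtOAc
Reagents that add atoms: none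
Why: Crossed Kolbe electrolysis: each carboxylate gives up one electron at the platinum anode, the acyloxy radical loses CO2 at once, and the primary radicals 8 and 9, born side by side at high concentration in the layer next to the electrode, combine to form the C11–C12 sp3–sp3 bond while carboxyl protons are reduced to H2 at the cathode. Joining a fatty acid to an ω-acyloxy or half-ester acid in this way is long-established practice, so only the molecule is new. No ring is closed and no stereocentre arises. Cross- versus homo-coupling is statistical, so the fivefold excess of cheap 7 should steer most of 8 into 10, and the by-products differ from 10 by whole ester units (the hydrocarbon homodimer of 7 has none, the homodimer of 6 has twice as many), so silica gel should separate them easily. The radical rather than the carbocation (Hofer–Moest) pathway is favoured by the unsubstituted α-carbons, the smooth platinum surface, the high current density, the weakly acidic medium and the absence of foreign electrolyte anions, and the benzene ring should be spared because O-acetylation lifts its oxidation potential to about that of an alkylbenzene and the adsorbed carboxylate film keeps the neutral arene end away from the anode. MeCN in place of the customary MeOH removes the nucleophile that would strip the aryl acetate in a carboxylate buffer, the warm medium dissolves 7, the heptane phase takes up the waxy products before they can coat the electrodes, and stopping while free acid remains keeps the medium from turning basic.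

Step 6
Reactants: 10 hexacosyl 3-(4-acetoxyphenyl)propanoate
Product: 11 hexacosyl 3-(4-hydroxyphenyl)propanoate
Conditions: pyrrolidine (3 equiv), THF, 30 °C; wash with cold 0.5 M citric acid, recrystallise
Reagents that add atoms: none
Why: Chemoselective aminolysis of an aryl ester: the aryloxide is a far better leaving group than a hexacosyl alkoxide, so a secondary amine near room temperature should cleave only the acetate, and because no alcohol, alkoxide or hydroxide is present the wax ester can be neither transesterified nor saponified.

Compound list
1 | phloretic acid (3-(4-hydroxyphenyl)propanoic acid) | O=C(O)CCc1ccc(O)cc1 | starting material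
2 | O-acetylphloretic acid (3-(4-acetoxyphenyl)propanoic acid) | CC(=O)Oc1ccc(CCC(=O)O)cc1 | intermediate
3 | sabinic acid (12-hydroxydodecanoic acid) | OCCCCCCCCCCCC(=O)O | starting material
4 | benzyl 12-hydroxydodecanoate | OCCCCCCCCCCCC(=O)OCc1ccccc1 | intermediate
5 | benzyl 12-{[3-(4-acetoxyphenyl)propanoyl]oxy}dodecanoate | CC(=O)Oc1ccc(CCC(=O)OCCCCCCCCCCCC(=O)OCc2ccccc2)cc1 | intermediate
6 | 12-{[3-(4-acetoxyphenyl)propanoyl]oxy}dodecanoic acid | CC(=O)Oc1ccc(CCC(=O)OCCCCCCCCCCCC(=O)O)cc1 | intermediate
7 | palmitic acid (hexadecanoic acid) | CCCCCCCCCCCCCCCC(=O)O | starting material
8 | 11-{[3-(4-acetoxyphenyl)propanoyl]oxy}undecyl radical (not isolated) | [CH2]CCCCCCCCCCOC(=O)CCc1ccc(OC(C)=O)cc1 | intermediate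
9 | pentadecyl radical (not isolated) | [CH2]CCCCCCCCCCCCCC | intermediate
10 | hexacosyl 3-(4-acetoxyphenyl)propanoate | CCCCCCCCCCCCCCCCCCCCCCCCCCOC(=O)CCc1ccc(OC(C)=O)cc1 | intermediate
11 | hexacosyl 3-(4-hydroxyphenyl)propanoate | CCCCCCCCCCCCCCCCCCCCCCCCCCOC(=O)CCc1ccc(O)cc1 | target

Total step count: 6
Longest linear sequence: 5 steps (1 to 11 through steps 1, 3, 4, 5, 6; the branch from 3 through steps 2, 3, 4, 5, 6 is equally long)

Steps most likely to fail

Step 5. The run may stall or consume the valuable half in three ways:
- anodic attack on the benzene ring, with film growth on the platinum
- loss of the acetate during the run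
- coating of the electrodes by wax

The fallback keeps the same C11–C12 cut but makes the bond reductively, without an anode. Setting out from 6, condensation with N-hydroxyphthalimide (DIC, catalytic DMAP, CH2Cl2) should give the redox-active 1,3-dioxoisoindolin-2-yl ester F1. Bought 1-bromopentadecane is converted with Mg in THF into pentadecylmagnesium bromide F2. F2 is then treated with ZnCl2 (0.5 equiv) to give dipentadecylzinc F3, so that no free Grignard reagent meets the aryl acetate. A nickel-catalysed decarboxylative alkyl–alkyl Negishi-type coupling of F1 with F3 then rejoins the route at 10. Its conditions are catalytic NiCl2·DME and 4,4'-di-tert-butyl-2,2'-bipyridine in THF/DMF at rt.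

Step 6. Aminolysis may be sluggish because the wax ester dissolves poorly, and forcing it may bring attack on the hexacosyl ester. The fallback gives up selective cleavage in favour of selective esterification. Setting out from 10, LiOH in THF/H2O at 50 °C cleaves both esters, and acidification and extraction deliver 1-hexacosanol F4. F4 is then esterified with an excess of 1 under Fischer conditions (catalytic p-TsOH·H2O, toluene, reflux with a Dean–Stark trap). A phenol is not acylated under these acid-equilibrium conditions. This path comes back to the route at 11.

Step 3. DMAP may carry the acetyl group from the aryl acetate onto the primary alcohol, or the activated acid may undergo an O-to-N acyl shift to an unreactive N-acylurea. The fallback activates the alcohol instead of the acid. Setting out from 2 and 4, a Mitsunobu esterification (PPh3, DIAD, THF, 0 °C to rt) lets the carboxylate of 2 displace the phosphonium-activated primary oxygen of 4 with no acyl-transfer catalyst present. It rejoins the route at 5. This detour makes no new compound (F0).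

Further compounds
F1 | step 5 | 1,3-dioxoisoindolin-2-yl 12-{[3-(4-acetoxyphenyl)propanoyl]oxy}dodecanoate | CC(=O)Oc1ccc(CCC(=O)OCCCCCCCCCCCC(=O)ON2C(=O)c3ccccc3C2=O)cc1
F2 | step 5 | pentadecylmagnesium bromide | CCCCCCCCCCCCCCC[Mg]Br
F3 | step 5 | dipentadecylzinc | CCCCCCCCCCCCCCC[Zn]CCCCCCCCCCCCCCC
F4 | step 6 | 1-hexacosanol | CCCCCCCCCCCCCCCCCCCCCCCCCCO
F0 | step 3 | none | none
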